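**Retrosynthetic overview**
1. Niveusin B ⇐ ring-closing metathesis (C4=C5) of the seco hydroxy-enone 21; the 3,10-hemiketal then closes transannularly.
2. 21 ⇐ C7–C8 Barbier allylation joining aldehyde 10 (C1–C4, C8–C10, C14, C15) and allylic bromide 17 (C5–C7, C11–C13), then angeloylation and global deprotection/lactonisation.
3. 10 ⇐ geraniol: Sharpless epoxidation sets C10, oxidative cleavage gives a γ-lactone, an alkenyllithium adds C4/C15, and the enone is masked as a methyl ketal.
4. 17 ⇐ crotonaldehyde + methyl propiolate: asymmetric alkynylation sets C6, then Red-Al/I2 and Stille hydroxymethylation.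
5. Ring order: temporary THF ketal → γ-lactone → 10-membered carbocycle (RCM) → hemiketal THF.

Atom labels (C1–C15) use germacrane numbering throughout.
Assumption: (S,S)-ProPhenol gives the (R)-carbinol 13; if the opposite sense is found, the (R,R)-ligand is used and nothing else changes.

---

**Fragment A (aldehyde 10)**

**Step 1**
Reactants: 1 geraniol
Product: 2 (2S,3S)-2,3-epoxygeraniol
Conditions: Ti(OiPr)4 (cat.), L-(+)-DET, TBHP, 4 Å MS, CH2Cl2, −20 °C
Reagents that add atoms: tert-butyl hydroperoxide, CC(C)(C)OO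
Why: Sharpless asymmetric epoxidation; the Ti/L-(+)-tartrate complex delivers oxygen to one face of the allylic alcohol (about 95% ee), fixing the future C10 C–O stereocentre.

**Step 2**
Reactants: 2 (2S,3S)-2,3-epoxygeraniol
Product: 3 (S)-3,7-dimethyloct-6-ene-1,3-diol
Conditions: Red-Al, THF, 0 °C
Reagents that add atoms: none
Why: Hydroxyl-directed reductive epoxide opening delivers hydride to C2, giving the 1,3-diol with the tertiary C–O bond (and its configuration) untouched.

**Step 3**
Reactants: 3 (S)-3,7-dimethyloct-6-ene-1,3-diol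
Product: 4 (S)-3-hydroxy-3,7-dimethyloct-6-en-1-yl pivalate
Conditions: PivCl, pyridine, CH2Cl2, 0 °C
Reagents that add atoms: pivaloyl chloride, CC(C)(C)C(=O)Cl
Why: Selective acylation of the primary over the tertiary alcohol; the pivalate tolerates RuO4 and is later removed without acid.

**Step 4**
Reactants: 4 pivalate
Product: 5 2-[(S)-2-methyl-5-oxotetrahydrofuran-2-yl]ethyl pivalate
Conditions: RuCl3·xH2O (cat.), NaIO4, CCl4/MeCN/H2O, rt
Reagents that add atoms: sodium periodate, [Na+].[O-]I(=O)(=O)=O
Why: RuO4 oxidative cleavage of the trisubstituted alkene gives the C3 acid, which lactonises onto the tertiary alcohol; the stereocentre is not involved.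

**Step 5**
Reactants: 6 2-bromoprop-2-en-1-ol
Product: 7 [(2-bromoallyl)oxy]triisopropylsilane
Conditions: TIPSCl, imidazole, DMF, rt
Reagents that add atoms: TIPSCl, CC(C)[Si](Cl)(C(C)C)C(C)C
Why: Silyl protection; the bulky TIPS group suppresses retro-Brook migration in the derived vinyllithium.

**Step 6**
Reactants: 5 lactone; 7 bromoalkene
Product: 8 2-[(2S,5RS)-5-methoxy-2-methyl-5-{3-[(triisopropylsilyl)oxy]prop-1-en-2-yl}tetrahydrofuran-2-yl]ethyl pivalate (anomeric mixture at C3)
Conditions: 7, t-BuLi (2 equiv), Et2O, −78 °C; add 5, −78 °C; AcOH quench; then MeOH, HC(OMe)3, PPTS (cat.), 0 °C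
Reagents that add atoms: methanol, CO
Why: Br/Li exchange and single 1,2-addition to the γ-lactone (stable lactolate at −78 °C, hindered pivalate spared), then acid-catalysed ketalisation masks the α-methylene ketone; the anomeric mixture is irrelevant because the ketal is hydrolysed before ring closure.

**Step 7**
Reactants: 8 methyl ketal pivalate
Product: 9 2-[(2S,5RS)-5-methoxy-2-methyl-5-{3-[(triisopropylsilyl)oxy]prop-1-en-2-yl}tetrahydrofuran-2-yl]ethanol
Conditions: DIBAL-H, CH2Cl2, −78 °C; Rochelle salt
Reagents that add atoms: none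
Why: Reductive ester cleavage under non-acidic conditions; acid must be avoided because the free C8–OH would transketalise onto C3, and TIPS ether, ketal and alkene are inert.

**Step 8**
Reactants: 9 alcohol
Product: 10 2-[(2S,5RS)-5-methoxy-2-methyl-5-{3-[(triisopropylsilyl)oxy]prop-1-en-2-yl}tetrahydrofuran-2-yl]acetaldehyde
Conditions: Dess–Martin periodinane, NaHCO3, CH2Cl2, 0 °C → rt
Reagents that add atoms: none
Why: Buffered Dess–Martin oxidation gives the C8 aldehyde without ketal loss or β-elimination.

**Fragment B (bromide 17)**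

**Step 9**
Reactants: 11 (E)-crotonaldehyde; 12 methyl propiolate
Product: 13 methyl (R,E)-4-hydroxyhept-5-en-2-ynoate
Conditions: Me2Zn, (S,S)-ProPhenol (10 mol %), Ph3P=O (20 mol %), toluene, 4 °C
Reagents that add atoms: none (both reactants are incorporated)
Why: Zn–ProPhenol-catalysed asymmetric alkynylation of an enal; the dinuclear zinc catalyst selects the aldehyde face and sets C6 (R).

**Step 10**
Reactants: 13 ynoate
Product: 14 methyl (R,2Z,5E)-4-hydroxy-2-iodohepta-2,5-dienoate
Conditions: Red-Al, THF, −72 °C; EtOAc; then I2, −78 → 0 °C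
Reagents that add atoms: iodine, II
Why: Alkoxide-directed trans-hydroalumination gives a chelated vinylalanate (Al on C11, cis to C6), and iodinolysis with retention gives the Z-iodide.

**Step 11**
Reactants: 14 iodo alcohol
Product: 15 methyl (R,2Z,5E)-4-[(tert-butyldimethylsilyl)oxy]-2-iodohepta-2,5-dienoate
Conditions: TBSCl, imidazole, DMF, rt
Reagents that add atoms: TBSCl, CC(C)(C)[Si](C)(C)Cl
Why: Standard silylation; the bulky non-chelating OTBS group is the later π-facial control element.

**Step 12**
Reactants: 15 vinyl iodide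
Product: 16 methyl (R,2E,5E)-4-[(tert-butyldimethylsilyl)oxy]-2-(hydroxymethyl)hepta-2,5-dienoate
Conditions: Bu3SnCH2OH, Pd(PPh3)4 (5 mol %), toluene, 90 °C
Reagents that add atoms: (tributylstannyl)methanol, OC[Sn](CCCC)(CCCC)CCCC
Why: Stille coupling installs C13 with retention of olefin geometry (C6 cis to CH2OH).

**Step 13**
Reactants: 16 allylic alcohol
Product: 17 methyl (R,2Z,5E)-2-(bromomethyl)-4-[(tert-butyldimethylsilyl)oxy]hepta-2,5-dienoate
Conditions: CBr4, PPh3, 2,6-lutidine, CH2Cl2, 0 °C
Reagents that add atoms: carbon tetrabromide, BrC(Br)(Br)Br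
Why: Appel bromination of the primary allylic alcohol gives the thermodynamically preferred (Z)-2-(bromomethyl)enoate.

**Union and endgame**

**Step 14**
Reactants: 10 aldehyde; 17 allylic bromide
Product: 18 methyl (3R,4R)-3-[(1R,2E)-1-(TBSO)but-2-en-1-yl]-4-hydroxy-5-[(2S,5RS)-5-methoxy-2-methyl-5-(3-TIPSO-prop-1-en-2-yl)tetrahydrofuran-2-yl]-2-methylenepentanoate (6R,7R,8R,10S)
Conditions: In powder, THF/pH 7 phosphate buffer (3:1), rt
Reagents that add atoms: none
Why: Barbier allylation; the Z-configured 2-(methoxycarbonyl)allylindium reacts through a chair Zimmerman–Traxler transition state to give the 7,8-relationship, and A1,3-strain-controlled attack anti to the C6–OTBS group gives the 6,7-relationship.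

**Step 15**
Reactants: 18 alcohol; 19 angelic acid
Product: 20 the C8 (Z)-2-methylbut-2-enoate of 18
Conditions: 19, 2,4,6-trichlorobenzoyl chloride, Et3N, toluene, rt; then 18, DMAP, rt → 40 °C
Reagents that add atoms: angelic acid, C/C=C(/C)C(=O)O
Why: Yamaguchi esterification acylates the hindered C8–OH through the mixed anhydride without Z→E isomerisation to the tiglate; C8 is not inverted.

**Step 16**
Reactants: 20 angelate
Product: 21 (1R,3S)-3-hydroxy-7-(hydroxymethyl)-3-methyl-1-[(2R,3R)-4-methylidene-5-oxo-2-[(E)-prop-1-enyl]oxolan-3-yl]-6-oxooct-7-en-1-yl (Z)-2-methylbut-2-enoate (in equilibrium with its cyclic hemiketals)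
Conditions: aq. HF (48 %), MeCN, 0 °C → rt; then PPTS (cat.), CH2Cl2, rt
Reagents that add atoms: water, O
Why: One acidic operation removes TBS and TIPS, hydrolyses the methyl ketal and lactonises C6–OH onto the methyl ester to give the trans-fused α-methylene-γ-lactone; no stereocentre is touched.

**Step 17**
Reactants: 21 seco hydroxy-enone
Product: 22 niveusin B
Conditions: Hoveyda–Grubbs II (20 mol %), 1,4-benzoquinone (40 mol %), toluene (1 mM), 80 °C
Reagents that add atoms: none
Why: Ring-closing metathesis; the Ru carbene forms at the propenyl group (propene lost) and closes onto the 1,1-disubstituted C4 olefin to give the cis-in-ring (4Z) alkene, and the C10–OH then adds transannularly to the C3 ketone, where the bridge geometry allows only the (3R)-hemiketal.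

---

**Compound list**
1 | geraniol | CC(C)=CCC/C(C)=C/CO | starting material
2 | (2S,3S)-2,3-epoxygeraniol | CC(C)=CCC[C@]1(C)O[C@H]1CO | intermediate
3 | (S)-3,7-dimethyloct-6-ene-1,3-diol | CC(C)=CCC[C@](C)(O)CCO | intermediate
4 | (S)-3-hydroxy-3,7-dimethyloct-6-en-1-yl pivalate | CC(C)=CCC[C@](C)(O)CCOC(=O)C(C)(C)C | intermediate
5 | 2-[(S)-2-methyl-5-oxotetrahydrofuran-2-yl]ethyl pivalate | O=C1CC[C@@](C)(CCOC(=O)C(C)(C)C)O1 | intermediate
6 | 2-bromoprop-2-en-1-ol | C=C(Br)CO | starting material
7 | [(2-bromoallyl)oxy]triisopropylsilane | C=C(Br)CO[Si](C(C)C)(C(C)C)C(C)C | intermediate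
8 | methyl ketal pivalate (10S; C3 anomers) | C=C(CO[Si](C(C)C)(C(C)C)C(C)C)C1(OC)CC[C@@](C)(CCOC(=O)C(C)(C)C)O1 | intermediate
9 | methyl ketal alcohol (10S; C3 anomers) | C=C(CO[Si](C(C)C)(C(C)C)C(C)C)C1(OC)CC[C@@](C)(CCO)O1 | intermediate
10 | methyl ketal aldehyde (10S; C3 anomers) | C=C(CO[Si](C(C)C)(C(C)C)C(C)C)C1(OC)CC[C@@](C)(CC=O)O1 | intermediate
11 | (E)-crotonaldehyde | C/C=C/C=O | starting material
12 | methyl propiolate | C#CC(=O)OC | starting material
13 | methyl (R,E)-4-hydroxyhept-5-en-2-ynoate | COC(=O)C#C[C@H](O)/C=C/C | intermediate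
14 | methyl (R,2Z,5E)-4-hydroxy-2-iodohepta-2,5-dienoate | COC(=O)/C(I)=C/[C@H](O)/C=C/C | intermediate
15 | methyl (R,2Z,5E)-4-(TBSO)-2-iodohepta-2,5-dienoate | COC(=O)/C(I)=C/[C@H](O[Si](C)(C)C(C)(C)C)/C=C/C | intermediate
16 | methyl (R,2E,5E)-4-(TBSO)-2-(hydroxymethyl)hepta-2,5-dienoate | COC(=O)/C(CO)=C/[C@H](O[Si](C)(C)C(C)(C)C)/C=C/C | intermediate
17 | methyl (R,2Z,5E)-2-(bromomethyl)-4-(TBSO)hepta-2,5-dienoate | COC(=O)/C(CBr)=C/[C@H](O[Si](C)(C)C(C)(C)C)/C=C/C | intermediate
18 | Barbier adduct (6R,7R,8R,10S; C3 anomers) | C=C(C(=O)OC)[C@@H]([C@H](O[Si](C)(C)C(C)(C)C)/C=C/C)[C@H](O)C[C@@](C)(O1)CCC1(OC)C(=C)CO[Si](C(C)C)(C(C)C)C(C)C | intermediate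
19 | angelic acid, (Z)-2-methylbut-2-enoic acid | C/C=C(/C)C(=O)O | starting material
20 | C8 angelate of 18 | C=C(C(=O)OC)[C@@H]([C@H](O[Si](C)(C)C(C)(C)C)/C=C/C)[C@H](OC(=O)/C(C)=C\C)C[C@@](C)(O1)CCC1(OC)C(=C)CO[Si](C(C)C)(C(C)C)C(C)C | intermediate
21 | seco hydroxy-enone lactone (6R,7R,8R,10S), open form | C=C1C(=O)O[C@H](/C=C/C)[C@H]1[C@H](OC(=O)/C(C)=C\C)C[C@@](C)(O)CCC(=O)C(=C)CO | intermediate
22 | niveusin B (3R,6R,7R,8R,10S; 4Z) | C=C1C(=O)O[C@@H]2/C=C(/CO)[C@@]3(O)CC[C@@](C)(C[C@@H](OC(=O)/C(C)=C\C)[C@@H]12)O3 | target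

---

**Totals**
Total steps: 17.
Longest linear sequence: 11 (steps 1–4, 6–8, 14–17, from geraniol). The other branches are 5 steps (9–13) and 1 step (5).

**Three steps most likely to fail, with fallbacks**
1. **Step 14, Barbier stereocontrol.** The π-facial control by C6–OTBS may be wrong or weak, and indium salts may erode the ketal. Fallback: use the cyclic 3-(bromomethyl)-5-propenylbutenolide, where the ring forces the new C7 bond anti to C6, and then correct C8 by oxidation to the ketone and directed reduction, or by Mitsunobu inversion with angelic acid.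
2. **Step 17, RCM on the unprotected hydroxy-enone/hemiketal.** The hindered 1,1-disubstituted olefin may not react, the enone may oligomerise, or the E-olefin may form. Fallback: move the ring closure to C7–C8, installing the Z-C4=C5 olefin beforehand by Stille coupling of a C4 vinylstannane with a C5 Z-vinyl iodide, and close the ten-membered ring by intramolecular Zn/In Barbier (or Nozaki–Hiyama–Kishi) allylation.
3. **Step 6, alkenyllithium addition to the lactone and ketalisation.** Risks are retro-Brook migration, double addition, attack on the pivalate, and MeOH conjugate addition. Fallback: open lactone 5 to the Weinreb amide, silylate the tertiary alcohol, add the alkenyllithium to give the open-chain enone, carry C3 as a protected allylic alcohol after Luche reduction, and re-oxidise with MnO2 just before ring closure.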